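## Retrosynthetic overview

1. The hydroperoxide comes last: target 24 from the (3'R)-allylic alcohol 22 by mesylation and SN2 displacement with H2O2. Alcohol 22 comes from aldehyde 20 and 2-bromopropene (Ni/Cr coupling), and 20 from the allyl group of acetate 19 (anti-Markovnikov Wacker).
2. The ten-membered ring (second and last ring formed) is closed at C4–C5 by an intramolecular Ni/Cr coupling of vinyl iodide–aldehyde 17. The (5E) geometry and the 6-methyl come from Negishi carboalumination of a terminal alkyne.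
3. The C2 tertiary alcohol comes from Cu-catalysed enantioselective β-borylation/oxidation of an (E)-enamide. The trans-cyclopropane (first ring formed) comes from a catalytic asymmetric Corey–Chaykovsky reaction on enone 9.
4. Enone 9 comes from ynal 7. Its aldehyde (C10), alkyne arm (C5–C8) and quaternary C9 are released together by Eschenmoser–Tanabe fragmentation of the epoxide of (R)-4-allyl-4-methylcyclohex-2-enone 4; the allyl group later becomes the side chain.
5. Enone 4 comes from enantioselective desymmetrising CuH reduction of the prochiral dienone 3, itself made by oxidative dearomatising para-allylation of p-cresol 1 with allyltrimethylsilane 2.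

Locants: bicyclo[8.1.0]undecane numbering of the target is used (C1 and C10 = cyclopropane CH, C11 = cyclopropane CH2, C2 = C(OH)CH3, C4 = CHOAc, C5=C6, C9 = quaternary carbon, side chain C1'–C5').

Assumption: in every catalyst-controlled step (2, 6, 9, 11, 14) the ligand antipode that gives the drawn configuration is used; multi-carbon building blocks are numbered as starting materials and simpler atom donors are given under "Reagents that add atoms".

## Route

Step 1
Reactants: 1 p-cresol (4-methylphenol); 2 allyltrimethylsilane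
Product: 3 4-methyl-4-(prop-2-en-1-yl)cyclohexa-2,5-dien-1-one
Conditions: PhI(OAc)2 (1.1 equiv), 2 (3 equiv), (CF3)2CHOH, -15 °C to rt
Reagents that add atoms: none
Why: Oxidative Hosomi–Sakurai dearomatisation, in which PhI(OAc)2 in the fluorinated alcohol turns the phenol into a phenoxenium-type species that the allylsilane captures at the methyl-bearing para carbon, giving the all-carbon quaternary centre as a prochiral cross-conjugated dienone.

Step 2
Reactants: 3 4-methyl-4-(prop-2-en-1-yl)cyclohexa-2,5-dien-1-one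
Product: 4 (4R)-4-methyl-4-(prop-2-en-1-yl)cyclohex-2-en-1-one
Conditions: Cu(OAc)2 (5 mol %), (R)-DTBM-SEGPHOS (5.5 mol %), (EtO)2MeSiH (1.05 equiv), t-BuOH (1.1 equiv), toluene, -40 °C
Reagents that add atoms: none
Why: Desymmetrising copper hydride conjugate reduction, in which the bulky bisphosphine–CuH complex reduces only one of the two enantiotopic enone C=C bonds so that the quaternary carbon becomes the (R)-stereocentre (C9 of the target), while one equivalent of silane at low temperature limits over-reduction.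

Step 3
Reactants: 4 (4R)-4-methyl-4-(prop-2-en-1-yl)cyclohex-2-en-1-one
Product: 5 (5R)-5-methyl-5-(prop-2-en-1-yl)-7-oxabicyclo[4.1.0]heptan-2-one (both epoxide diastereomers)
Conditions: 30% H2O2, NaOH (0.2 equiv), MeOH, 0 °C
Reagents that add atoms: hydrogen peroxide, OO
Why: Weitz–Scheffer nucleophilic epoxidation of the enone, where the facial mixture at the two epoxide carbons does not matter because both lose their stereochemistry in step 4 and the quaternary centre is not touched.

Step 4
Reactants: 5 (5R)-5-methyl-5-(prop-2-en-1-yl)-7-oxabicyclo[4.1.0]heptan-2-one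
Product: 7 (2R)-2-methyl-2-(prop-2-en-1-yl)hex-5-ynal, via epoxy tosylhydrazone 6 (not isolated)
Conditions: TsNHNH2 (1.05 equiv), AcOH/CH2Cl2 1:1, -20 °C to rt
Reagents that add atoms: 4-methylbenzenesulfonohydrazide, Cc1ccc(cc1)S(=O)(=O)NN (its atoms stay in 6 only)
Why: Eschenmoser–Tanabe fragmentation, in which the epoxy tosylhydrazone loses N2 and sulfinate with cleavage of the epoxide C–C bond to give the terminal alkyne and the aldehyde on the quaternary carbon, whose configuration is untouched and cannot epimerise.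

Step 5
Reactants: 7 (2R)-2-methyl-2-(prop-2-en-1-yl)hex-5-ynal; 8 1-(triphenyl-λ5-phosphanylidene)propan-2-one
Product: 9 (3E,5R)-5-methyl-5-(prop-2-en-1-yl)non-3-en-8-yn-2-one
Conditions: toluene, 100 °C
Reagents that add atoms: none
Why: Wittig olefination with a stabilised acyl ylide, which gives the (E)-enone selectively and tolerates the hindered aldehyde, the alkyne and the allyl group.

Step 6
Reactants: 9 (3E,5R)-5-methyl-5-(prop-2-en-1-yl)non-3-en-8-yn-2-one
Product: 10 1-[(1S,2S)-2-[(4R)-4-methyloct-1-en-7-yn-4-yl]cyclopropyl]ethan-1-one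
Conditions: Me3S(O)I (1.2 equiv), NaH (1.2 equiv), LaLi3(L)3 (10 mol %, L = chiral 6,6'-tethered biphenyl-2,2'-diolate), NaI (10 mol %), THF/toluene, rt
Reagents that add atoms: trimethylsulfoxonium iodide, C[S+](C)(C)=O.[I-]
Why: Catalytic asymmetric Corey–Chaykovsky cyclopropanation, in which conjugate addition of dimethylsulfoxonium methylide to the (E)-enone held in the chiral LaLi3(L)3 aryloxide pocket and 3-exo-tet closure give the trans-cyclopropyl ketone, the catalyst fixing the two new centres as (1S,2S) (C1 and C10 of the target) and the E geometry fixing the trans relationship.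

Step 7
Reactants: 10 1-[(1S,2S)-2-[(4R)-4-methyloct-1-en-7-yn-4-yl]cyclopropyl]ethan-1-one; 11 diethyl {2-[methoxy(methyl)amino]-2-oxoethyl}phosphonate
Product: 12 (2E)-N-methoxy-N-methyl-3-[(1S,2S)-2-[(4R)-4-methyloct-1-en-7-yn-4-yl]cyclopropyl]but-2-enamide
Conditions: NaH (1.0 equiv relative to 11), THF, 0 to 65 °C; minor Z isomer removed on silica
Reagents that add atoms: none
Why: Horner–Wadsworth–Emmons olefination of the methyl ketone, which places the larger cyclopropyl group trans to the amide carbonyl in the major (E)-isomer and does not epimerise the cyclopropane, whose trans arrangement is also the thermodynamic one.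

Step 8
Reactants: 12 (2E)-N-methoxy-N-methyl-3-[(1S,2S)-2-[(4R)-4-methyloct-1-en-7-yn-4-yl]cyclopropyl]but-2-enamide
Product: 14 (2E)-3-[(1S,2S)-2-[(4R,7E)-8-iodo-4,7-dimethylocta-1,7-dien-4-yl]cyclopropyl]-N-methoxy-N-methylbut-2-enamide, via alkenylalane 13 (not isolated)
Conditions: AlMe3 (3 equiv), Cp2ZrCl2 (1 equiv), CH2Cl2, 0 °C to rt; then I2, THF, -30 °C
Reagents that add atoms: trimethylaluminium, C[Al](C)C; iodine, II
Why: Negishi zirconium-promoted carboalumination, in which syn addition of methyl and aluminium across the terminal alkyne followed by iodinolysis with retention gives the (E)-vinyl iodide that fixes the C5=C6 geometry and the 6-methyl of the target, while the alkenes and the amide are inert to AlMe3 under these conditions.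

Step 9
Reactants: 14 (2E)-3-[(1S,2S)-2-[(4R,7E)-8-iodo-4,7-dimethylocta-1,7-dien-4-yl]cyclopropyl]-N-methoxy-N-methylbut-2-enamide
Product: 16 (3S)-3-hydroxy-3-[(1S,2S)-2-[(4R,7E)-8-iodo-4,7-dimethylocta-1,7-dien-4-yl]cyclopropyl]-N-methoxy-N-methylbutanamide, via tertiary boronate 15 (not isolated)
Conditions: CuCl (5 mol %), (R,R)-QuinoxP* (6 mol %), NaOtBu (8 mol %), B2pin2 (1.2 equiv), MeOH (2 equiv), THF, rt; then 30% H2O2, 1 M NaOH, 0 °C
Reagents that add atoms: bis(pinacolato)diboron, CC1(C)OB(OC1(C)C)B1OC(C)(C)C(C)(C)O1 (boron stays in 15 only); hydrogen peroxide, OO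
Why: Copper-catalysed enantioselective conjugate borylation of the β,β-disubstituted enamide followed by stereoretentive C–B oxidation, which sets the tertiary alcohol (C2 of the target) as (S) under catalyst control and spares the vinyl iodide because its borylation would need stoichiometric alkoxide base.

Step 10
Reactants: 16 (3S)-3-hydroxy-3-[(1S,2S)-2-[(4R,7E)-8-iodo-4,7-dimethylocta-1,7-dien-4-yl]cyclopropyl]-N-methoxy-N-methylbutanamide
Product: 17 (3S)-3-hydroxy-3-[(1S,2S)-2-[(4R,7E)-8-iodo-4,7-dimethylocta-1,7-dien-4-yl]cyclopropyl]butanal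
Conditions: i-Bu2AlH (2.2 equiv), THF, -78 °C; aq potassium sodium tartrate
Reagents that add atoms: none
Why: Weinreb amide reduction, in which the chelated aluminium hemiaminal survives at -78 °C and releases the aldehyde only on work-up, so there is no over-reduction and the vinyl iodide and all stereocentres are untouched.

Step 11
Reactants: 17 (3S)-3-hydroxy-3-[(1S,2S)-2-[(4R,7E)-8-iodo-4,7-dimethylocta-1,7-dien-4-yl]cyclopropyl]butanal
Product: 18 (1S,2S,4S,5E,9R,10S)-2,6,9-trimethyl-9-(prop-2-en-1-yl)bicyclo[8.1.0]undec-5-ene-2,4-diol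
Conditions: CrCl2 (6 equiv), chiral 2-(2-sulfonamidophenyl)oxazoline ligand (6.6 equiv), Et3N (6.6 equiv), NiCl2 (0.2 equiv), THF, 0.002 M, rt
Reagents that add atoms: none
Why: Intramolecular Nozaki–Hiyama–Kishi reaction, in which the alkenylchromium species formed from the vinyl iodide under nickel catalysis adds to the aldehyde with retention of the E geometry to close the ten-membered ring at C4–C5, and the sulfonamide-bound chromium directs attack to the aldehyde face that gives the (4S)-alcohol.

Step 12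
Reactants: 18 (1S,2S,4S,5E,9R,10S)-2,6,9-trimethyl-9-(prop-2-en-1-yl)bicyclo[8.1.0]undec-5-ene-2,4-diol
Product: 19 (1S,2S,4S,5E,9R,10S)-2-hydroxy-2,6,9-trimethyl-9-(prop-2-en-1-yl)bicyclo[8.1.0]undec-5-en-4-yl acetate
Conditions: Ac2O (1.2 equiv), pyridine, DMAP (5 mol %), CH2Cl2, 0 °C
Reagents that add atoms: acetic anhydride, CC(=O)OC(C)=O
Why: Chemoselective DMAP-catalysed esterification, in which the secondary allylic alcohol is acetylated while the hindered tertiary cyclopropylcarbinol does not react, and no stereocentre is touched.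

Step 13
Reactants: 19 (1S,2S,4S,5E,9R,10S)-2-hydroxy-2,6,9-trimethyl-9-(prop-2-en-1-yl)bicyclo[8.1.0]undec-5-en-4-yl acetate
Product: 20 (1S,2S,4S,5E,9R,10S)-2-hydroxy-2,6,9-trimethyl-9-(3-oxopropyl)bicyclo[8.1.0]undec-5-en-4-yl acetate
Conditions: PdCl2(PhCN)2 (10 mol %), CuCl2·2H2O (10 mol %), AgNO2 (5 mol %), O2 (1 atm), t-BuOH/MeNO2 15:1, rt
Reagents that add atoms: dioxygen, O=O
Why: Aldehyde-selective (anti-Markovnikov) Wacker oxidation under nitrite co-catalysis, which oxidises only the monosubstituted alkene to the terminal aldehyde because the trisubstituted ring alkene is too hindered to react.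

Step 14
Reactants: 20 (1S,2S,4S,5E,9R,10S)-2-hydroxy-2,6,9-trimethyl-9-(3-oxopropyl)bicyclo[8.1.0]undec-5-en-4-yl acetate; 21 2-bromoprop-1-ene
Product: 22 (1S,2S,4S,5E,9R,10S)-2-hydroxy-9-[(3R)-3-hydroxy-4-methylpent-4-en-1-yl]-2,6,9-trimethylbicyclo[8.1.0]undec-5-en-4-yl acetate
Conditions: 21 (3 equiv), CrCl2 (6 equiv), chiral 2-(2-sulfonamidophenyl)oxazoline ligand (6.6 equiv), Et3N (6.6 equiv), NiCl2 (0.2 equiv), THF, rt
Reagents that add atoms: none
Why: Intermolecular asymmetric Nozaki–Hiyama–Kishi isopropenylation, in which the ligand-bound alkenylchromium reagent adds to one aldehyde face to give the (3'R)-allylic alcohol under reagent control, while the acetate, the tertiary alcohol and the ring alkene are inert to organochromium species.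

Step 15
Reactants: 22 (1S,2S,4S,5E,9R,10S)-2-hydroxy-9-[(3R)-3-hydroxy-4-methylpent-4-en-1-yl]-2,6,9-trimethylbicyclo[8.1.0]undec-5-en-4-yl acetate
Product: 24 (1S,2S,4S,5E,9R,10S)-9-[(3S)-3-hydroperoxy-4-methylpent-4-en-1-yl]-2-hydroxy-2,6,9-trimethylbicyclo[8.1.0]undec-5-en-4-yl acetate (CNP0302713.3), via allylic mesylate 23 (not isolated)
Conditions: MsCl (1.2 equiv), Et3N (1.5 equiv), CH2Cl2, -65 °C; then anhydrous H2O2 in Et2O (excess), -78 to -20 °C
Reagents that add atoms: methanesulfonyl chloride, CS(=O)(=O)Cl (stays in 23 only); hydrogen peroxide, OO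
Why: Selective mesylation of the secondary allylic alcohol followed by SN2 perhydrolysis, in which the strongly nucleophilic H2O2 displaces the sulfonate with inversion to give the (3'S)-hydroperoxide, the low temperature and non-ionising solvent suppressing SN1 and SN2' pathways and the tertiary alcohol staying unsulfonylated.

## Compound list

1 | p-cresol (4-methylphenol) | Cc1ccc(O)cc1 | starting material
2 | allyltrimethylsilane | C=CC[Si](C)(C)C | starting material
3 | 4-methyl-4-(prop-2-en-1-yl)cyclohexa-2,5-dien-1-one | C=CCC1(C)C=CC(=O)C=C1 | intermediate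
4 | (4R)-4-methyl-4-(prop-2-en-1-yl)cyclohex-2-en-1-one | C=CC[C@@]1(C)CCC(=O)C=C1 | intermediate
5 | (5R)-5-methyl-5-(prop-2-en-1-yl)-7-oxabicyclo[4.1.0]heptan-2-one, both epoxide diastereomers | C=CC[C@@]1(C)CCC(=O)C2OC21 | intermediate
6 | 4-methylbenzenesulfonylhydrazone of 5 (epoxy tosylhydrazone, not isolated) | C=CC[C@@]1(C)CCC(=NNS(=O)(=O)c2ccc(C)cc2)C2OC21 | intermediate
7 | (2R)-2-methyl-2-(prop-2-en-1-yl)hex-5-ynal | C=CC[C@@](C=O)(C)CCC#C | intermediate
8 | 1-(triphenyl-λ5-phosphanylidene)propan-2-one | CC(=O)C=P(c1ccccc1)(c1ccccc1)c1ccccc1 | starting material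
9 | (3E,5R)-5-methyl-5-(prop-2-en-1-yl)non-3-en-8-yn-2-one | C=CC[C@@](/C=C/C(C)=O)(C)CCC#C | intermediate
10 | 1-[(1S,2S)-2-[(4R)-4-methyloct-1-en-7-yn-4-yl]cyclopropyl]ethan-1-one | CC(=O)[C@H]1C[C@@H]1[C@@](C)(CC=C)CCC#C | intermediate
11 | diethyl {2-[methoxy(methyl)amino]-2-oxoethyl}phosphonate | CCOP(=O)(CC(=O)N(C)OC)OCC | starting material
12 | (2E)-N-methoxy-N-methyl-3-[(1S,2S)-2-[(4R)-4-methyloct-1-en-7-yn-4-yl]cyclopropyl]but-2-enamide | CON(C)C(=O)/C=C(\C)[C@H]1C[C@@H]1[C@@](C)(CC=C)CCC#C | intermediate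
13 | dimethyl(alkenyl)alane from syn-methylalumination of the alkyne of 12, Al on the terminal carbon, E (not isolated) | CON(C)C(=O)/C=C(\C)[C@H]1C[C@@H]1[C@@](C)(CC=C)CC/C(C)=C/[Al](C)C | intermediate
14 | (2E)-3-[(1S,2S)-2-[(4R,7E)-8-iodo-4,7-dimethylocta-1,7-dien-4-yl]cyclopropyl]-N-methoxy-N-methylbut-2-enamide | CON(C)C(=O)/C=C(\C)[C@H]1C[C@@H]1[C@@](C)(CC=C)CC/C(C)=C/I | intermediate
15 | (3R)-3-[(1S,2S)-2-[(4R,7E)-8-iodo-4,7-dimethylocta-1,7-dien-4-yl]cyclopropyl]-N-methoxy-N-methyl-3-(4,4,5,5-tetramethyl-1,3,2-dioxaborolan-2-yl)butanamide (not isolated) | CON(C)C(=O)C[C@](C)(B2OC(C)(C)C(C)(C)O2)[C@H]1C[C@@H]1[C@@](C)(CC=C)CC/C(C)=C/I | intermediate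
16 | (3S)-3-hydroxy-3-[(1S,2S)-2-[(4R,7E)-8-iodo-4,7-dimethylocta-1,7-dien-4-yl]cyclopropyl]-N-methoxy-N-methylbutanamide | CON(C)C(=O)C[C@](C)(O)[C@H]1C[C@@H]1[C@@](C)(CC=C)CC/C(C)=C/I | intermediate
17 | (3S)-3-hydroxy-3-[(1S,2S)-2-[(4R,7E)-8-iodo-4,7-dimethylocta-1,7-dien-4-yl]cyclopropyl]butanal | O=CC[C@](C)(O)[C@H]1C[C@@H]1[C@@](C)(CC=C)CC/C(C)=C/I | intermediate
18 | (1S,2S,4S,5E,9R,10S)-2,6,9-trimethyl-9-(prop-2-en-1-yl)bicyclo[8.1.0]undec-5-ene-2,4-diol | C=CC[C@@]1(C)CC/C(C)=C/[C@@H](O)C[C@](C)(O)[C@H]2C[C@@H]21 | intermediate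
19 | (1S,2S,4S,5E,9R,10S)-2-hydroxy-2,6,9-trimethyl-9-(prop-2-en-1-yl)bicyclo[8.1.0]undec-5-en-4-yl acetate | C=CC[C@@]1(C)CC/C(C)=C/[C@@H](OC(C)=O)C[C@](C)(O)[C@H]2C[C@@H]21 | intermediate
20 | (1S,2S,4S,5E,9R,10S)-2-hydroxy-2,6,9-trimethyl-9-(3-oxopropyl)bicyclo[8.1.0]undec-5-en-4-yl acetate | O=CCC[C@@]1(C)CC/C(C)=C/[C@@H](OC(C)=O)C[C@](C)(O)[C@H]2C[C@@H]21 | intermediate
21 | 2-bromoprop-1-ene | C=C(C)Br | starting material
22 | (1S,2S,4S,5E,9R,10S)-2-hydroxy-9-[(3R)-3-hydroxy-4-methylpent-4-en-1-yl]-2,6,9-trimethylbicyclo[8.1.0]undec-5-en-4-yl acetate | C=C(C)[C@@H](CC[C@@]1(C)CC/C(C)=C/[C@@H](OC(C)=O)C[C@](C)(O)[C@H]2C[C@@H]21)O | intermediate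
23 | (1S,2S,4S,5E,9R,10S)-2-hydroxy-9-[(3R)-3-(methanesulfonyloxy)-4-methylpent-4-en-1-yl]-2,6,9-trimethylbicyclo[8.1.0]undec-5-en-4-yl acetate (not isolated) | C=C(C)[C@@H](CC[C@@]1(C)CC/C(C)=C/[C@@H](OC(C)=O)C[C@](C)(O)[C@H]2C[C@@H]21)OS(C)(=O)=O | intermediate
24 | (1S,2S,4S,5E,9R,10S)-9-[(3S)-3-hydroperoxy-4-methylpent-4-en-1-yl]-2-hydroxy-2,6,9-trimethylbicyclo[8.1.0]undec-5-en-4-yl acetate (CNP0302713.3) | C=C(C)[C@H](CC[C@@]1(C)CC/C(C)=C/[C@@H](OC(C)=O)C[C@](C)(O)[C@H]2C[C@@H]21)OO | target

## Step count and weakest steps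

Total step count: 15. Longest linear sequence: 15 steps from p-cresol; the other four starting materials (2, 8, 11, 21) are commercial and enter directly.

**Step 2 (desymmetrising reduction).** The catalyst has to tell methyl from allyl on the quaternary carbon, so the enantiomeric excess may be only moderate, and some over-reduction is possible. The fallback sets out from 3. An achiral copper hydride system (Cu(OAc)2, 1,2-bis(diphenylphosphino)benzene, (EtO)2MeSiH, t-BuOH, toluene) reduces one enone unit without selectivity to give racemic 4-methyl-4-(prop-2-en-1-yl)cyclohex-2-en-1-one F1. This is resolved by preparative supercritical-fluid chromatography on a chiral stationary phase, and the (R)-enantiomer re-enters the route as 4. The approach changes from catalytic desymmetrisation to resolution.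

**Step 11 (ten-membered ring closure).** Ring strain, oligomerisation and retro-aldol loss of the β-hydroxy aldehyde can lower the yield, and the ring conformation may override the ligand in fixing C4. The fallback sets out from 16 and closes the ring at the ketone oxidation level. MeLi (1 equiv) and then t-BuLi (2.1 equiv) in THF at -100 to -40 °C under high dilution give the alkenyllithium lithium alkoxide of 16, F2. F2 attacks its own Weinreb amide, and work-up gives (1S,2S,5E,9R,10S)-2-hydroxy-2,6,9-trimethyl-9-(prop-2-en-1-yl)bicyclo[8.1.0]undec-5-en-4-one F3. Hydroxyl-directed Evans–Saksena reduction of F3 (Me4NBH(OAc)3, MeCN/AcOH, -30 °C) delivers hydride internally from the C2 oxygen to give the 1,3-anti diol, which rejoins the route at 18.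

**Step 15 (hydroperoxide formation).** The allylic mesylate can ionise, which would erode the configuration at C3', or react by SN2' to give the primary hydroperoxide, and the product is sensitive. The fallback sets out from 20. Wittig reaction with isopropylidenetriphenylphosphorane (from isopropyltriphenylphosphonium iodide and n-BuLi, THF, -78 °C to rt) gives (1S,2S,4S,5E,9S,10S)-2-hydroxy-2,6,9-trimethyl-9-(4-methylpent-3-en-1-yl)bicyclo[8.1.0]undec-5-en-4-yl acetate F4. In F4 the C9 descriptor changes for priority reasons only; the spatial arrangement is the same. Schenck ene reaction of F4 with singlet oxygen (O2, tetraphenylporphyrin, visible light, CH2Cl2, -20 °C) places the hydroperoxide at C3' with shift of the double bond to the isopropenyl position. The (3'S)-isomer is separated by HPLC from its C3' epimer and from the tertiary hydroperoxide regioisomer, and the route is rejoined at 24.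

Further compounds
F1 | step 2 | racemic 4-methyl-4-(prop-2-en-1-yl)cyclohex-2-en-1-one | C=CCC1(C)CCC(=O)C=C1
F2 | step 11 | alkenyllithium lithium alkoxide formed from 16 by deprotonation and iodine–lithium exchange | CON(C)C(=O)C[C@](C)(O[Li])[C@H]1C[C@@H]1[C@@](C)(CC=C)CC/C(C)=C/[Li]
F3 | step 11 | (1S,2S,5E,9R,10S)-2-hydroxy-2,6,9-trimethyl-9-(prop-2-en-1-yl)bicyclo[8.1.0]undec-5-en-4-one | C=CC[C@@]1(C)CC/C(C)=C/C(=O)C[C@](C)(O)[C@H]2C[C@@H]21
F4 | step 15 | (1S,2S,4S,5E,9S,10S)-2-hydroxy-2,6,9-trimethyl-9-(4-methylpent-3-en-1-yl)bicyclo[8.1.0]undec-5-en-4-yl acetate | CC(C)=CCC[C@@]1(C)CC/C(C)=C/[C@@H](OC(C)=O)C[C@](C)(O)[C@H]2C[C@@H]21
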